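**Assumptions (one line):** (R)-(−)-linalool is bought as the single enantiomer. The cis-linalool oxide and pyranoid by-products from step 2, and any minor C-4 (CH(CHO)) epimer from step 6, are removed by silica chromatography. I use "C-4" for the carbocycle carbon carrying the THF, which is a CH centre that later sits next to the carbinol carbon. Its configuration is set by substrate control from the adjacent quaternary centre, and I did not confirm the sense of that induction.

## Retrosynthetic overview
1. The target comes from its TBS ether by desilylation. That ether comes from Wittig methylenation of a hydroazulenone, which comes from a ketal by hydrolysis.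
2. The ketal is obtained by Myers reductive transposition of an allylic alcohol. This removes the Pauson–Khand carbonyl, places the ring-fusion H and the g=h alkene (g = the methyl-bearing sp² carbon, h = the former carbonyl carbon, both in the cyclopentene), and leaves the a-ketal intact (a = the ring carbon that becomes the exocyclic methylene).
3. The bicyclic enone (carbonyl at h) comes from an intramolecular Pauson–Khand [2+2+1] cycloaddition of a 1,8-enyne. This single step closes both the 7-ring and the cyclopentenone.
4. The enyne is built from (R)-linalool oxide acetate. The vinyl group is converted to CH₂CHO and cyanoethylated, Felkin propynyl addition sets the carbinol, and the nitrile is converted to a vinyl ketal. The THF ring is formed first, in steps 1–2.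

## Route

**Step 1**
Reactants: 1 (R)-(−)-linalool
Product: 2 (3R)-6,7-epoxylinalool, C-6 epimeric mixture
Conditions: mCPBA, NaHCO₃, CH₂Cl₂, 0 °C
Reagents that add atoms: mCPBA, O=C(OO)c1cccc(Cl)c1 (delivers O)
Why: Prilezhaev epoxidation is selective for the electron-rich trisubstituted alkene over the vinyl group. C-3 is untouched, so the quaternary centre stays R.

**Step 2**
Reactants: 2
Product: 3 trans-(2R,5R)-furanoid linalool oxide
Conditions: CSA (0.1 equiv), CH₂Cl₂, 0 °C → rt; chromatographic separation from the cis-furanoid and pyranoid isomers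
Reagents that add atoms: none
Why: Acid-catalysed 5-exo opening of the epoxide by the tertiary OH (epoxide ring-opening cyclisation) proceeds with inversion at C-6. C-3 is not involved, and the two epoxide epimers give the trans and cis THFs, so the trans isomer is isolated.

**Step 3**
Reactants: 3
Product: 4 tertiary acetate
Conditions: Ac₂O, DMAP (cat.), Et₃N, CH₂Cl₂, 40 °C
Reagents that add atoms: Ac₂O, CC(=O)OC(C)=O (adds acetyl)
Why: DMAP-catalysed acylation installs the tertiary acetate that the target carries and keeps it from interfering with later organometallic steps. No stereocentre is touched.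

**Step 4**
Reactants: 4
Product: 5 primary alcohol
Conditions: 9-BBN, THF, rt; then NaBO₃·4H₂O, THF/H₂O
Reagents that add atoms: hydrogen peroxide from perborate, OO (supplies the OH oxygen); 9-BBN, B1C2CCCC1CCC2 (boron leaves)
Why: Hydroboration–oxidation is anti-Markovnikov at the monosubstituted vinyl group. Mild perborate oxidation spares the tertiary acetate.

**Step 5**
Reactants: 5
Product: 6 aldehyde
Conditions: Dess–Martin periodinane, NaHCO₃, CH₂Cl₂, rt
Reagents that add atoms: none
Why: Mild oxidation gives the β-quaternary aldehyde, which is not epimerisable.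

**Step 6**
Reactants: 6; 7 acrylonitrile
Product: 8 cyano-aldehyde with the C-4 (CH(CHO)) centre set
Conditions: pyrrolidine (0.3 equiv), 7 (5 equiv), MeCN, 50 °C
Reagents that add atoms: acrylonitrile, C=CC#N (reactant 7; adds C₃H₂N)
Why: An enamine Michael addition (cyanoethylation) adds the three-carbon chain. The new α-centre is set by diastereofacial bias from the adjacent quaternary THF carbon, and the aldehyde α-centre is epimerisable, so the favoured epimer predominates.

**Step 7**
Reactants: 8; 9 1-propynyllithium
Product: 10 propargylic alcohol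
Conditions: propyne, n-BuLi, THF, −78 °C; then 8, −78 °C
Reagents that add atoms: 1-propynyllithium, CC#C[Li] (reactant 9; adds C₃H₃)
Why: A non-chelating lithium acetylide adds to the α-chiral aldehyde under Felkin–Anh control, with the quaternary carbon as the large group. At −78 °C it reacts with the aldehyde in preference to the nitrile, and the carbinol centre is set by substrate control.

**Step 8**
Reactants: 10
Product: 11 TBS ether
Conditions: TBSOTf, 2,6-lutidine, CH₂Cl₂, −78 → 0 °C
Reagents that add atoms: TBSOTf, C[Si](C)(C(C)(C)C)OS(=O)(=O)C(F)(F)F (adds TBS)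
Why: Silylation of the hindered secondary propargylic alcohol needs the triflate. The TBS group is stable through the later steps and is removed last.

**Step 9**
Reactants: 11; 12 vinylmagnesium bromide
Product: 13 vinyl ketone
Conditions: 12 (4 equiv), CuBr (cat.), THF, 0 °C → rt; then 1 M HCl, THF, rt
Reagents that add atoms: vinylmagnesium bromide, C=C[Mg]Br (reactant 12; adds C₂H₃); water, O (becomes the ketone O on imine hydrolysis)
Why: Cu-assisted Grignard addition to a nitrile stops at the magnesium ketimide, so there is no over-addition. Hydrolysis releases the vinyl ketone.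

**Step 10**
Reactants: 13
Product: 14 vinyl dioxolane (ketal)
Conditions: Me₃SiOCH₂CH₂OSiMe₃, TMSOTf (0.05 equiv), CH₂Cl₂, −78 → −20 °C
Reagents that add atoms: 1,2-bis(trimethylsilyloxy)ethane, C[Si](C)(C)OCCO[Si](C)(C)C (adds OCH₂CH₂O)
Why: Noyori ketalisation of the enone without Michael addition of glycol. The achiral ketal masks C-a, avoids a vinylogous-dicarbonyl after cyclisation, and gives a simple alkene for the Pauson–Khand step.

**Step 11**
Reactants: 14
Product: 15 hydroazulenone (cyclopentenone) ketal
Conditions: Co₂(CO)₈ (1.1 equiv), CH₂Cl₂, rt, 2 h; then NMO·H₂O (8 equiv), rt → 40 °C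
Reagents that add atoms: carbon monoxide from Co₂(CO)₈, [C-]#[O+] (becomes the C=O at h)
Why: Intramolecular Pauson–Khand [2+2+1] cycloaddition of the 1,8-enyne forms the 7-ring (new f–j bond) and the cyclopentenone. The methyl alkyne terminus becomes the enone α-carbon bearing methyl, and the new j–H centre is controlled by the tether stereocentres.

**Step 12**
Reactants: 15
Product: 16 allylic alcohol
Conditions: NaBH₄, CeCl₃·7H₂O, MeOH, −78 → 0 °C
Reagents that add atoms: none
Why: Luche 1,2-reduction. Hydride adds from the convex face (the face bearing the j–H), so OH ends up on the concave face.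

**Step 13**
Reactants: 16
Product: 17 ring-fusion-H, g=h alkene ketal
Conditions: o-O₂N-C₆H₄SO₂NHNH₂ (NBSH), PPh₃, DEAD, THF, −30 °C → rt
Reagents that add atoms: none (N₂, sulfinate, Ph₃PO and hydrazide are all lost)
Why: Myers reductive transposition. Mitsunobu displacement with NBSH inverts C-h, and the resulting allylic diazene loses N₂ by a retro-ene step. This puts the g=h alkene in place and delivers H to C-f suprafacially on the convex face, cis to j–H, which gives the cis ring fusion.

**Step 14**
Reactants: 17
Product: 18 hydroazulenone
Conditions: PPTS, acetone/H₂O, 55 °C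
Reagents that add atoms: water, O (becomes the ketone O)
Why: Mild acid-catalysed ketal hydrolysis. TBS, tertiary acetate, THF and trisubstituted alkene survive.

**Step 15**
Reactants: 18
Product: 19 TBS-protected target
Conditions: Ph₃P⁺CH₃ Br⁻, KOtBu, THF, 0 °C → rt
Reagents that add atoms: methylenetriphenylphosphorane, C=P(c1ccccc1)(c1ccccc1)c1ccccc1 (adds CH₂)
Why: Wittig methylenation installs the exocyclic methylene. No stereocentre is created, and the short, cold reaction limits epimerisation α to the ketone.

**Step 16**
Reactants: 19
Product: 20 target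
Conditions: HF·pyridine, pyridine/THF, rt
Reagents that add atoms: none
Why: Fluoride desilylation frees the secondary alcohol without touching the tertiary acetate, so the target is obtained with all centres intact.

## Compound list
1 | (R)-(−)-linalool | C=C[C@](C)(O)CCC=C(C)C | starting material
2 | (3R)-6,7-epoxylinalool (C-6 epimers) | C=C[C@](C)(O)CCC1OC1(C)C | intermediate
3 | 2-[(2R,5R)-5-ethenyl-5-methyloxolan-2-yl]propan-2-ol (trans-furanoid linalool oxide) | C=C[C@@]1(C)CC[C@H](C(C)(C)O)O1 | intermediate
4 | its tertiary acetate | C=C[C@@]1(C)CC[C@H](C(C)(C)OC(C)=O)O1 | intermediate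
5 | 2-[(2R,5R)-5-(2-hydroxyethyl)-5-methyloxolan-2-yl]propan-2-yl acetate | OCC[C@@]1(C)CC[C@H](C(C)(C)OC(C)=O)O1 | intermediate
6 | 2-[(2R,5R)-5-methyl-5-(2-oxoethyl)oxolan-2-yl]propan-2-yl acetate | O=CC[C@@]1(C)CC[C@H](C(C)(C)OC(C)=O)O1 | intermediate
7 | acrylonitrile | C=CC#N | starting material
8 | 4-[(2R,5R)-5-(2-acetoxypropan-2-yl)-2-methyloxolan-2-yl]-5-oxopentanenitrile (C-4 as in target) | N#CCC[C@@H]([C@@]1(C)CC[C@H](C(C)(C)OC(C)=O)O1)C=O | intermediate
9 | 1-propynyllithium | CC#C[Li] | starting material
10 | 5-hydroxy-4-[THF]oct-6-ynenitrile, carbinol as in target | N#CCC[C@@H]([C@@]1(C)CC[C@H](C(C)(C)OC(C)=O)O1)[C@@H](O)C#CC | intermediate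
11 | its TBS ether | N#CCC[C@@H]([C@@]1(C)CC[C@H](C(C)(C)OC(C)=O)O1)[C@@H](O[Si](C)(C)C(C)(C)C)C#CC | intermediate
12 | vinylmagnesium bromide | C=C[Mg]Br | starting material
13 | 7-(TBSO)-6-[THF]dec-1-en-8-yn-3-one | C=CC(=O)CC[C@@H]([C@@]1(C)CC[C@H](C(C)(C)OC(C)=O)O1)[C@@H](O[Si](C)(C)C(C)(C)C)C#CC | intermediate
14 | 2-vinyl-1,3-dioxolane ketal of 13 | C=CC1(CC[C@@H]([C@@]2(C)CC[C@H](C(C)(C)OC(C)=O)O2)[C@@H](O[Si](C)(C)C(C)(C)C)C#CC)OCCO1 | intermediate
15 | Pauson–Khand cyclopentenone (hydroazulenone dioxolane, f=g enone, h=O) | C15(OCCO5)CC[C@@H]([C@@]3(C)CC[C@H](C(C)(C)OC(C)=O)O3)[C@@H](O[Si](C)(C)C(C)(C)C)C2=C(C)C(=O)C[C@@H]12 | intermediate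
16 | allylic alcohol from Luche reduction of 15 | C15(OCCO5)CC[C@@H]([C@@]3(C)CC[C@H](C(C)(C)OC(C)=O)O3)[C@@H](O[Si](C)(C)C(C)(C)C)C2=C(C)[C@@H](O)C[C@@H]12 | intermediate
17 | transposed alkene ketal (g=h alkene, ring-fusion H) | C15(OCCO5)CC[C@@H]([C@@]3(C)CC[C@H](C(C)(C)OC(C)=O)O3)[C@@H](O[Si](C)(C)C(C)(C)C)[C@H]2C(C)=CC[C@@H]12 | intermediate
18 | hydroazulenone (ketone at a) | O=C1CC[C@@H]([C@@]3(C)CC[C@H](C(C)(C)OC(C)=O)O3)[C@@H](O[Si](C)(C)C(C)(C)C)[C@H]2C(C)=CC[C@@H]12 | intermediate
19 | TBS ether of the target | C=C1CC[C@@H]([C@@]3(C)CC[C@H](C(C)(C)OC(C)=O)O3)[C@@H](O[Si](C)(C)C(C)(C)C)[C@H]2C(C)=CC[C@@H]12 | intermediate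
20 | target | C=C1CC[C@@H]([C@@]2(C)CC[C@H](C(C)(C)OC(C)=O)O2)[C@@H](O)[C@H]2C(C)=CC[C@@H]12 | target

**Total step count:** 16
**Longest linear sequence:** 16 steps, from (R)-linalool.

## Three steps most likely to fail
1. **Step 11 (Pauson–Khand, 1,8-enyne → 5-7 bicycle).** Seven-membered PK closures are low-yielding, and j-stereocontrol is not guaranteed. Fallback: form the cycloheptene first by ring-closing metathesis of a diene made from aldehyde 8 by allyl and vinyl additions, then annulate the cyclopentenone by Nazarov cyclisation of a cycloheptenyl vinyl ketone.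
2. **Step 6 (enamine Michael; C-4 centre).** The diastereoselectivity from the adjacent quaternary centre is modest and could favour the wrong epimer. Fallback: cross-metathesis of 4 with allyl alcohol, then Johnson–Claisen rearrangement of the (E)-allylic alcohol, so a chair transition state sets the CH centre. Ozonolysis then gives the aldehyde.
3. **Step 13 (Myers transposition; ring-fusion H).** Facial selectivity in the Luche/Mitsunobu pair, or Mitsunobu elimination, could give trans-fusion or diene. Fallback: hydrogenate the f=g enone from the convex face to set the cis ring fusion, then form the thermodynamic enol triflate and reduce it with Pd/HCO₂H to place the g=h alkene.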